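**Retrosynthetic overview**

- Numbering of the target: dienone ring C1(=O), C2(allyl), C3, C4(OMe, quaternary), C5(OMe), C6. The side chain is C8(H)(CH3) on C4 and the benzylic C7H2. The strategy rests on the path O(C5)–C5–C4–C8–C7: bonding that oxygen to C7 closes a five-membered ring. This is the O1–C2 bond of a 2-aryl-3-methyl-2,3-dihydrobenzofuran in which C3a = C4, C3 = C8 and C7a = C5.
- Disconnections: the O-methyl group at C5 goes back to a vinylogous acid. The C7–H bond goes back to the C7–O1 bond (ionic hydrogenolysis in the forward sense). The C4–OMe bond goes back to a 6-hydroxy-dihydrobenzofuran (oxidative dearomatization in methanol).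
- The allyl group comes from O-allylation and Claisen rearrangement. The cis C2/C3 pair comes from enantioselective hydrogenation of a flat benzofuran. The benzofuran comes from 2,4-dihydroxyacetophenone and 3,4-dimethoxybenzoyl chloride by titanium keto–ester coupling.
- Ring order: both benzene rings are bought. The furan is closed in step 3 and saturated in step 4, the resorcinol ring is dearomatized in step 8, and the dihydrofuran is opened in step 9.

Key step: step 8

Assumption: the facial sense of the hydrogenation catalyst on 5 cannot be derived safely. The ligand enantiomer is therefore fixed by a test run, and the (2R,3S) configuration of 7 is confirmed (for example by X-ray analysis of a crystalline ester) before material is carried on.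

**Step 1**
Reactants: 1 2,4-dihydroxyacetophenone
Product: 2 2-hydroxy-4-(triisopropylsilyloxy)acetophenone
Conditions: TIPSCl (1.05 equiv), imidazole, DMF, 0 °C → rt
Reagents that add atoms: triisopropylsilyl chloride, CC(C)[Si](Cl)(C(C)C)C(C)C
Why: Selective phenol silylation should occur at the free 4-OH, because the 2-OH is tied up in a hydrogen bond to the acetyl carbonyl and is much less nucleophilic.

**Step 2**
Reactants: 2 2-hydroxy-4-(triisopropylsilyloxy)acetophenone; 3 3,4-dimethoxybenzoyl chloride
Product: 4 2-acetyl-5-(triisopropylsilyloxy)phenyl 3,4-dimethoxybenzoate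
Conditions: Et3N, DMAP (cat.), CH2Cl2, 0 °C → rt
Reagents that add atoms: none
Why: DMAP-catalysed O-acylation overcomes the chelation of the remaining phenol, and the amine base is too weak to start acyl migration to the acetyl methyl group.

**Step 3**
Reactants: 4 2-acetyl-5-(triisopropylsilyloxy)phenyl 3,4-dimethoxybenzoate
Product: 5 2-(3,4-dimethoxyphenyl)-3-methyl-6-(triisopropylsilyloxy)benzofuran
Conditions: TiCl3, Zn dust, THF, reflux, slow addition of 4 (high dilution)
Reagents that add atoms: none
Why: In this McMurry-type intramolecular keto–ester coupling, low-valent titanium joins the acetyl carbon (future C3) to the aroyl carbon (future C2), and deoxygenation gives the aromatic furan, a known route from 2-acyloxyaryl ketones to benzofurans.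

**Step 4**
Reactants: 5 2-(3,4-dimethoxyphenyl)-3-methyl-6-(triisopropylsilyloxy)benzofuran
Product: 6 (2R,3S)-2-(3,4-dimethoxyphenyl)-3-methyl-6-(triisopropylsilyloxy)-2,3-dihydrobenzofuran
Conditions: H2 (80 bar), [Ru(cod)(2-methylallyl)2] (5 mol %), SINpEt·HBF4 (10 mol %, one enantiomer, see assumption), KOt-Bu (cat.), n-hexane, 40 °C
Reagents that add atoms: none
Why: Proposed new method: the chiral Ru–bis(NHC) catalyst binds one π-face of the furan and delivers both hydrogens to that face of C2=C3, so methyl and aryl must end cis and the ligand decides which face reacts (3S, the future C8, and the temporary 2R); the closest known reaction type is the enantioselective hydrogenation of 2-aryl-, 2-alkyl- and 3-alkylbenzofurans with Ru–NHC or Ir–N,P catalysts, which spares the benzene rings, whereas a fully substituted 2-aryl-3-methyl furan bond lies outside the secured scope.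

**Step 5**
Reactants: 6 (2R,3S)-2-(3,4-dimethoxyphenyl)-3-methyl-6-(triisopropylsilyloxy)-2,3-dihydrobenzofuran
Product: 7 (2R,3S)-2-(3,4-dimethoxyphenyl)-3-methyl-2,3-dihydrobenzofuran-6-ol
Conditions: TBAF, AcOH (1.1 equiv each), THF, 0 °C
Reagents that add atoms: none
Why: Fluoride cleavage of an aryl silyl ether is fast, and the acetic acid buffer keeps the medium near neutral so neither stereocentre is at risk.

**Step 6**
Reactants: 7 (2R,3S)-2-(3,4-dimethoxyphenyl)-3-methyl-2,3-dihydrobenzofuran-6-ol; 8 allyl bromide
Product: 9 (2R,3S)-6-allyloxy-2-(3,4-dimethoxyphenyl)-3-methyl-2,3-dihydrobenzofuran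
Conditions: K2CO3, acetone, reflux
Reagents that add atoms: none
Why: This is a Williamson O-allylation of the only acidic OH group under mild carbonate conditions that do not touch the benzylic ether.

**Step 7**
Reactants: 9 (2R,3S)-6-allyloxy-2-(3,4-dimethoxyphenyl)-3-methyl-2,3-dihydrobenzofuran
Product: 11 (2R,3S)-5-allyl-2-(3,4-dimethoxyphenyl)-3-methyl-2,3-dihydrobenzofuran-6-ol, via Claisen ortho-dienone 10 (not isolated)
Conditions: PhNEt2, 200 °C, Ar, sealed tube
Reagents that add atoms: none
Why: In the aromatic Claisen rearrangement ([3,3] shift, then enolization of 10) C5 should be preferred because C7 is wedged between two oxygen substituents and the five-ring fusion favours C5=C6 double-bond character, any C7 isomer being removed by chromatography and the basic, acid-free medium leaving C2 and C3 unchanged.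

**Step 8**
Reactants: 11 (2R,3S)-5-allyl-2-(3,4-dimethoxyphenyl)-3-methyl-2,3-dihydrobenzofuran-6-ol
Product: 13 (2R,3R,3aS)-5-allyl-2-(3,4-dimethoxyphenyl)-3a-methoxy-3-methyl-3,3a-dihydrobenzofuran-6(2H)-one, via aryloxy-iodane 12 (not isolated)
Conditions: PhI(OAc)2 (1.1 equiv), MeOH, −10 → 0 °C
Reagents that add atoms: methanol, CO
Why: The phenol exchanges an acetate at iodine(III) to give 12, whose collapse with loss of iodobenzene and acetate places phenoxenium character on the ring, and methanol bonds to the para carbon C3a, which creates the C3a–OMe bond (C4–OMe of 16) and the cross-conjugated 2,5-dienone. The closest known reaction type is the iodine(III)- or lead(IV)-mediated para-methoxylation of 4-alkylphenols to para-quinol ethers, which is documented for 6-hydroxy-2-aryl-3-methyl-2,3-dihydrobenzofurans of the benzofuranoid neolignan class. No ring is closed here, and the dihydrofuran already present acts only as a stereochemical template. The one new stereocentre, C3a, is under substrate control: the C3 methyl on the adjacent carbon and the C2 aryl lie on the same face of the nearly flat bicycle, so methanol should enter from the free face and give OMe trans to methyl, that is (3R,3aS), which maps onto (4R,8R) of the target. The site selectivity needed is para over ortho, and it is secured because C5 carries the allyl group, attack at C3a produces the stabilised vinylogous ester O1–C7a=C7–C6=O, and the fully substituted C3a cannot rearomatize. Only the phenol can bind to iodine, so the allyl and dimethoxyphenyl groups should survive at this temperature.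

**Step 9**
Reactants: 13 (2R,3R,3aS)-5-allyl-2-(3,4-dimethoxyphenyl)-3a-methoxy-3-methyl-3,3a-dihydrobenzofuran-6(2H)-one
Product: 15 (4R)-2-allyl-5-hydroxy-4-methoxy-4-[(2R)-1-(3,4-dimethoxyphenyl)propan-2-yl]cyclohexa-2,5-dien-1-one, via benzylic cation 14 (not isolated)
Conditions: Et3SiH (10 equiv), CF3CO2H (5 equiv), CH2Cl2, −40 → 0 °C; pH 5 buffer work-up
Reagents that add atoms: none
Why: Proposed new method: protonation of the dienone carbonyl makes O1 the leaving group of a vinylogous carboxylic acid, the C2–O1 bond ionizes to the 3,4-dimethoxybenzyl cation 14, and because recapture by oxygen or by the enol carbon is expected to be reversible under these conditions while hydride transfer from the excess silane is not, the equilibria should drain to 15 with C4 and C8 untouched and the monosubstituted allyl alkene inert; the closest known reaction type is ionic hydrogenation (silane plus acid) of electron-rich benzylic ethers and esters, including the silane-scavenged acidolysis of dimethoxybenzyl ethers and the reductive opening of 2-arylchromans.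

**Step 10**
Reactants: 15 (4R)-2-allyl-5-hydroxy-4-methoxy-4-[(2R)-1-(3,4-dimethoxyphenyl)propan-2-yl]cyclohexa-2,5-dien-1-one
Product: 16 (4R)-2-allyl-4,5-dimethoxy-4-[(2R)-1-(3,4-dimethoxyphenyl)propan-2-yl]cyclohexa-2,5-dien-1-one (target)
Conditions: MeOH, HC(OMe)3 (3 equiv), PPTS (cat.), rt
Reagents that add atoms: methanol, CO
Why: Acid-catalysed enol etherification of a cyclic 1,3-dicarbonyl is reversible, so the two possible enol ethers interconvert through a common ketal and should settle on the cross-conjugated 2,5-dienone, which is expected but not proven to be the more stable isomer, with the orthoformate removing water and no stereocentre involved.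

**Compound list**

| No. | Name | SMILES | Role |
|---|---|---|---|
| 1 | 2,4-dihydroxyacetophenone | CC(=O)c1ccc(O)cc1O | starting material |
| 2 | 2-hydroxy-4-(triisopropylsilyloxy)acetophenone | CC(=O)c1ccc(O[Si](C(C)C)(C(C)C)C(C)C)cc1O | intermediate |
| 3 | 3,4-dimethoxybenzoyl chloride | COc1ccc(cc1OC)C(Cl)=O | starting material |
| 4 | 2-acetyl-5-(triisopropylsilyloxy)phenyl 3,4-dimethoxybenzoate | CC(=O)c1ccc(O[Si](C(C)C)(C(C)C)C(C)C)cc1OC(=O)c1ccc(OC)c(OC)c1 | intermediate |
| 5 | 2-(3,4-dimethoxyphenyl)-3-methyl-6-(triisopropylsilyloxy)benzofuran | Cc1c(-c2ccc(OC)c(OC)c2)oc2cc(O[Si](C(C)C)(C(C)C)C(C)C)ccc12 | intermediate |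
| 6 | (2R,3S)-2-(3,4-dimethoxyphenyl)-3-methyl-6-(triisopropylsilyloxy)-2,3-dihydrobenzofuran | c1cc2[C@H](C)[C@H](c3ccc(OC)c(OC)c3)Oc2cc1O[Si](C(C)C)(C(C)C)C(C)C | intermediate |
| 7 | (2R,3S)-2-(3,4-dimethoxyphenyl)-3-methyl-2,3-dihydrobenzofuran-6-ol | c1cc2[C@H](C)[C@H](c3ccc(OC)c(OC)c3)Oc2cc1O | intermediate |
| 8 | allyl bromide | C=CCBr | starting material |
| 9 | (2R,3S)-6-allyloxy-2-(3,4-dimethoxyphenyl)-3-methyl-2,3-dihydrobenzofuran | C=CCOc1ccc2[C@H](C)[C@H](c3ccc(OC)c(OC)c3)Oc2c1 | intermediate |
| 10 | (2R,3S)-5-allyl-2-(3,4-dimethoxyphenyl)-3-methyl-3,5-dihydrobenzofuran-6(2H)-one, Claisen ortho-dienone, C5 undefined (not isolated) | C=CCC1C=C2[C@H](C)[C@H](c3ccc(OC)c(OC)c3)OC2=CC1=O | intermediate |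
| 11 | (2R,3S)-5-allyl-2-(3,4-dimethoxyphenyl)-3-methyl-2,3-dihydrobenzofuran-6-ol | C=CCc1cc2[C@H](C)[C@H](c3ccc(OC)c(OC)c3)Oc2cc1O | intermediate |
| 12 | acetoxy(phenyl)-λ3-iodanyl ether of 11, aryloxy-iodane (not isolated) | C=CCc1cc2[C@H](C)[C@H](c3ccc(OC)c(OC)c3)Oc2cc1OI(OC(C)=O)c1ccccc1 | intermediate |
| 13 | (2R,3R,3aS)-5-allyl-2-(3,4-dimethoxyphenyl)-3a-methoxy-3-methyl-3,3a-dihydrobenzofuran-6(2H)-one | C=CCC1=C[C@]2(OC)[C@H](C)[C@H](c3ccc(OC)c(OC)c3)OC2=CC1=O | intermediate |
| 14 | ring-opened 3,4-dimethoxybenzyl cation bearing the enol form of the vinylogous acid (not isolated) | C=CCC1=C[C@](OC)([C@H](C)[CH+]c2ccc(OC)c(OC)c2)C(O)=CC1=O | intermediate |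
| 15 | (4R)-2-allyl-5-hydroxy-4-methoxy-4-[(2R)-1-(3,4-dimethoxyphenyl)propan-2-yl]cyclohexa-2,5-dien-1-one | C=CCC1=C[C@](OC)([C@H](C)Cc2ccc(OC)c(OC)c2)C(O)=CC1=O | intermediate |
| 16 | (4R)-2-allyl-4,5-dimethoxy-4-[(2R)-1-(3,4-dimethoxyphenyl)propan-2-yl]cyclohexa-2,5-dien-1-one | C=CCC1=C[C@](OC)([C@H](C)Cc2ccc(OC)c(OC)c2)C(OC)=CC1=O | target |

Total step count: 10. Longest linear sequence: 10 steps (1 → 16).

**Steps most likely to fail**

1. Step 9 (Proposed new method).
   - Risks: after ionization, hydride transfer may lose out to intramolecular capture of the cation by the enol carbon C6, a five-membered closure to a bicyclo[3.2.1]octane skeleton. It may also lose out to loss of the C8 proton followed by reprotonation, which would scramble C8, or to acid-induced dienone–phenol migration.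
   - Fallback (known chemistry, sets out from 9, returns at 16): ring opening and dearomatization are inverted. Compound 9 is a secondary 3,4-dimethoxybenzyl aryl ether. Its C2–O1 bond is cleaved with Et3SiH/CF3CO2H in CH2Cl2 at 0 °C, the standard silane-scavenged acidolysis of such ethers, to give 5-allyloxy-2-[(2R)-1-(3,4-dimethoxyphenyl)propan-2-yl]phenol F1. MeI/K2CO3 in acetone gives 4-allyloxy-1-[(2R)-1-(3,4-dimethoxyphenyl)propan-2-yl]-2-methoxybenzene F2. Claisen rearrangement in PhNEt2 at 200 °C gives 2-allyl-4-[(2R)-1-(3,4-dimethoxyphenyl)propan-2-yl]-5-methoxyphenol F3. PhI(OAc)2 in MeOH then gives 16 directly, together with (4S)-2-allyl-4,5-dimethoxy-4-[(2R)-1-(3,4-dimethoxyphenyl)propan-2-yl]cyclohexa-2,5-dien-1-one F4.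
   - Cost and benefit: F4 has to be separated by chromatography, because only the open-chain C8 centre now biases the attack. The C5 methyl ether is in place before the oxidation, so step 10 is bypassed as well.

2. Step 4 (Proposed new method).
   - Risks: turnover at the fully substituted C2=C3 bond may be slow, discrimination between the two faces may be poor, or a benzene ring may be over-reduced.
   - Fallback (known chemistry, sets out from 5, returns at 7): catalyst control is replaced by resolution. Heterogeneous syn hydrogenation (H2, Pd/C, EtOAc, stopped after one equivalent) gives racemic cis-2-(3,4-dimethoxyphenyl)-3-methyl-6-(triisopropylsilyloxy)-2,3-dihydrobenzofuran F5. TBAF/AcOH gives racemic cis-2-(3,4-dimethoxyphenyl)-3-methyl-2,3-dihydrobenzofuran-6-ol F6. Acylation with (1S)-camphanoyl chloride (Et3N, DMAP, CH2Cl2) gives the (2R,3S)-dihydrobenzofuran-6-yl (1S,4R)-camphanate F7 and the (2S,3R)-dihydrobenzofuran-6-yl (1S,4R)-camphanate F8. These are separated by crystallization or chromatography, and F7 is saponified (K2CO3, MeOH) to 7.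

3. Step 10.
   - Risks: the equilibrium may settle on etherification of the less hindered oxygen remote from the quaternary carbon, or prolonged acid contact may start rearrangement of the quinol ether.
   - Fallback (sets out from 15, returns at 16): thermodynamic control is given up for irreversible methylation with recycling. TMSCHN2 in toluene/MeOH at 0 °C methylates both oxygens of the ambident vinylogous acid. Compound 16 is then separated by chromatography from (6R)-4-allyl-3,6-dimethoxy-6-[(2R)-1-(3,4-dimethoxyphenyl)propan-2-yl]cyclohexa-2,4-dien-1-one F9. F9 is hydrolysed with dilute LiOH in THF/water back to 15 and methylated again.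

**Further compounds**
F1 | step 9 | 5-allyloxy-2-[(2R)-1-(3,4-dimethoxyphenyl)propan-2-yl]phenol | C=CCOc1ccc([C@H](C)Cc2ccc(OC)c(OC)c2)c(O)c1
F2 | step 9 | 4-allyloxy-1-[(2R)-1-(3,4-dimethoxyphenyl)propan-2-yl]-2-methoxybenzene | C=CCOc1ccc([C@H](C)Cc2ccc(OC)c(OC)c2)c(OC)c1
F3 | step 9 | 2-allyl-4-[(2R)-1-(3,4-dimethoxyphenyl)propan-2-yl]-5-methoxyphenol | C=CCc1cc([C@H](C)Cc2ccc(OC)c(OC)c2)c(OC)cc1O
F4 | step 9 | (4S)-2-allyl-4,5-dimethoxy-4-[(2R)-1-(3,4-dimethoxyphenyl)propan-2-yl]cyclohexa-2,5-dien-1-one | C=CCC1=C[C@@](OC)([C@H](C)Cc2ccc(OC)c(OC)c2)C(OC)=CC1=O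
F5 | step 4 | racemic cis-2-(3,4-dimethoxyphenyl)-3-methyl-6-(triisopropylsilyloxy)-2,3-dihydrobenzofuran (both enantiomers) | c1cc2[C@H](C)[C@H](c3ccc(OC)c(OC)c3)Oc2cc1O[Si](C(C)C)(C(C)C)C(C)C.c1cc2[C@@H](C)[C@@H](c3ccc(OC)c(OC)c3)Oc2cc1O[Si](C(C)C)(C(C)C)C(C)C
F6 | step 4 | racemic cis-2-(3,4-dimethoxyphenyl)-3-methyl-2,3-dihydrobenzofuran-6-ol (both enantiomers) | c1cc2[C@H](C)[C@H](c3ccc(OC)c(OC)c3)Oc2cc1O.c1cc2[C@@H](C)[C@@H](c3ccc(OC)c(OC)c3)Oc2cc1O
F7 | step 4 | (2R,3S)-2-(3,4-dimethoxyphenyl)-3-methyl-2,3-dihydrobenzofuran-6-yl (1S,4R)-camphanate | c1cc2[C@H](C)[C@H](c3ccc(OC)c(OC)c3)Oc2cc1OC(=O)[C@@]45CC[C@@](C)(C(=O)O4)C5(C)C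
F8 | step 4 | (2S,3R)-2-(3,4-dimethoxyphenyl)-3-methyl-2,3-dihydrobenzofuran-6-yl (1S,4R)-camphanate | c1cc2[C@@H](C)[C@@H](c3ccc(OC)c(OC)c3)Oc2cc1OC(=O)[C@@]45CC[C@@](C)(C(=O)O4)C5(C)C
F9 | step 10 | (6R)-4-allyl-3,6-dimethoxy-6-[(2R)-1-(3,4-dimethoxyphenyl)propan-2-yl]cyclohexa-2,4-dien-1-one | C=CCC1=C[C@](OC)([C@H](C)Cc2ccc(OC)c(OC)c2)C(=O)C=C1OC
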